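A direct plan would dress a resorcinol ring one substituent at a time (bromine between two MOM ethers, C–H borylation and oxidation, phenoxide C-prenylation, ortho-formylation) and would close the 6-bromochromone A1. It would then add 4-(methoxymethoxy)phenylboronic acid to C2 with Pd(OCOCF3)2 and a chiral pyridine–oxazoline ligand to give the bromoflavanone A2, would attach the hydroxylated five-carbon chain at C6 by a conjunctive cross-coupling and oxidation to give the tris-MOM ether A3, and would end with acid deprotection. Its weakest steps would be: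
- the conjunctive coupling that would turn A2 into A3 at the doubly ortho-substituted C6–Br next to a base-labile flavanone, because that reaction type is unknown on such a halide and the remote carbinol centre would depend on the ligand alone;
- the ortho C-prenylation of a phenoxide on the way to A1, because O-alkylation and double alkylation would compete;
- the five-step decoration of the arene before A1, which would add length without adding complexity.

The route rests on the C4a–C5 bond. Ring A is not bought as a benzene but folded last, as in the biosynthesis, from a poly-β-carbonyl chain whose two ends are masked in rings: C4/C8a as an enantiopure 2-aryl-2,3-dihydro-4H-pyran-4-one (ring C, C2 already set) and C5 as a γ-lactone onto the side-chain oxygen, a mask that the carbinol carbon, γ to C5, invites. One Claisen condensation closes and aromatises ring A, places prenyl at C8 and the hydroxyalkyl chain at C6 by their position in the chain, and releases the (R)-carbinol. No aryl halide, no cross-coupling, no phenoxide C-prenylation and no arene decoration remain.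

Key step: step 7

Remark: flavanone numbering (O1, C2–C8a) is used for the chain carbons also before the rings exist.
Assumption: the absolute sense of the two catalyst-controlled steps (3 and 5) is assigned by analogy with simple alkyl oxiranes and aryl aldehydes and would be checked on the first run; the other catalyst antipode would be taken if needed.

Step 1
Reactants: 1 methyl acetoacetate; 2 prenyl bromide (1-bromo-3-methylbut-2-ene)
Product: 4 methyl 7-methyl-3-oxooct-6-enoate, via acetoacetate dianion 3 (not isolated)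
Conditions: NaH (1.1 equiv), THF, 0 °C; n-BuLi (1.05 equiv), 0 °C; 2 (1.0 equiv), 0 °C → rt; 1 M HCl
Reagents that add atoms: none
Why: Weiler dianion alkylation: the terminal (γ) carbanion of the acetoacetate dianion is the more nucleophilic site, so prenyl bromide is taken up there by SN2 and the future C8 receives its prenyl group as an sp3 carbanion, where C-alkylation is the rule.

Step 2
Reactants: 5 methacrolein
Product: 6 rac-2-(prop-1-en-2-yl)oxirane
Conditions: Me3S+ I− (1.1 equiv), NaH (1.1 equiv), DMSO/THF, −5 °C; 5, −5 °C → rt; distil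
Reagents that add atoms: trimethylsulfonium iodide, C[S+](C)C.[I-]
Why: Corey–Chaykovsky epoxidation: the unstabilised sulfonium ylide adds to the aldehyde carbon (1,2) and the betaine closes with loss of dimethyl sulfide, giving the racemic alkenyl oxirane.

Step 3
Reactants: 6 rac-2-(prop-1-en-2-yl)oxirane
Product: 7 (2S)-2-(prop-1-en-2-yl)oxirane
Conditions: (S,S)-N,N′-bis(3,5-di-tert-butylsalicylidene)cyclohexane-1,2-diaminocobalt acetate (0.5 mol%), H2O (0.55 equiv), neat, 0 °C → rt; distil
Reagents that add atoms: none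
Why: Jacobsen hydrolytic kinetic resolution: the trivalent cobalt–salen catalyst hydrates the R epoxide at its CH2 terminus much faster, so the S epoxide, which carries the future carbinol centre, should be recovered by distillation from the diol.

Step 4
Reactants: 4 methyl 7-methyl-3-oxooct-6-enoate; 7 (2S)-2-(prop-1-en-2-yl)oxirane
Product: 9 (5R)-3-(5-methylhex-4-enoyl)-5-(prop-1-en-2-yl)oxolan-2-one (C3 epimers), via hydroxy keto ester 8 (not isolated)
Conditions: NaOMe (1.0 equiv), MeOH, 0 °C; 7 (1.3 equiv), 45 °C; AcOH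
Reagents that add atoms: none
Why: Alkylation of a β-keto ester enolate by an epoxide followed by lactonisation (the classical route to α-acyl-γ-butyrolactones): SN2 attack at the unhindered CH2 leaves the stereocentre of 7 untouched (S in 7 becomes R in 9 by a change of priorities only), and the alkoxide closes onto the methyl ester.

Step 5
Reactants: 10 methyl (E)-3-methoxybut-2-enoate; 11 4-[(tert-butyldimethylsilyl)oxy]benzaldehyde
Product: 13 (6S)-6-{4-[(tert-butyldimethylsilyl)oxy]phenyl}-4-methoxy-5,6-dihydro-2H-pyran-2-one, via Brassard diene 12 (not isolated)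
Conditions: 10, LDA (1.1 equiv), THF, −78 °C; TMSCl (1.2 equiv), → rt; evaporate, pentane, filter; then 11 (0.8 equiv), Ti(OiPr)4 (10 mol%), (S)-2-[(3,5-di-tert-butyl-2-hydroxybenzylidene)amino]-3,3-dimethylbutan-1-ol (11 mol%), 4 Å molecular sieves, toluene, −20 °C; TFA, CH2Cl2, 0 °C
Reagents that add atoms: none
Why: Catalytic enantioselective hetero-Diels–Alder reaction (Mukaiyama aldol–lactonisation pathway) of Brassard's diene with an aryl aldehyde: the chiral titanium Schiff-base Lewis acid shields one face of the aldehyde and sets the future C2 (6S in the lactone), and acid collapses the adduct to the 4-methoxy lactone.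

Step 6
Reactants: 9 (5R)-3-(5-methylhex-4-enoyl)-5-(prop-1-en-2-yl)oxolan-2-one; 13 (6S)-6-{4-[(tert-butyldimethylsilyl)oxy]phenyl}-4-methoxy-5,6-dihydro-2H-pyran-2-one
Product: 16 (2S)-2-{4-[(tert-butyldimethylsilyl)oxy]phenyl}-6-{5-methyl-1-oxo-1-[(5R)-2-oxo-5-(prop-1-en-2-yl)oxolan-3-yl]hex-4-en-2-yl}-2,3-dihydro-4H-pyran-4-one (diastereomers at C6 and C8), via lactone dianion 14 (not isolated), via open-chain adduct 15 (not isolated)
Conditions: 9 (2.0 equiv), LDA (4.0 equiv), THF, −78 → 0 °C; 13 (1.0 equiv), −78 → −30 °C; AcOH; then TsOH·H2O (10 mol%), CH2Cl2, 0 °C → rt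
Reagents that add atoms: water, O
Why: γ-Acylation of a β-keto ester-type dianion by a lactone (Huckin–Weiler) followed by a Stork–Danheiser-type acid transposition: the C8 carbanion adds to the lactone carbonyl (future C8a), and acid closes the hemiketal, dehydrates it and hydrolyses the methyl enol ether to the dihydropyranone, so that the O1–C8a bond is fixed before ring A exists, C2 is not touched, and the new centres at C6 and C8 are uncontrolled and later become sp2.

Step 7
Reactants: 16 (2S)-2-{4-[(tert-butyldimethylsilyl)oxy]phenyl}-6-{5-methyl-1-oxo-1-[(5R)-2-oxo-5-(prop-1-en-2-yl)oxolan-3-yl]hex-4-en-2-yl}-2,3-dihydro-4H-pyran-4-one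
Product: 18 (2S)-2-{4-[(tert-butyldimethylsilyl)oxy]phenyl}-5,7-dihydroxy-6-[(2R)-2-hydroxy-3-methylbut-3-en-1-yl]-8-(3-methylbut-2-en-1-yl)-2,3-dihydro-4H-chromen-4-one, via cyclic trione 17 (not isolated)
Conditions: DBU (2.5 equiv), MeCN (0.02 M), 0 °C → rt; aq. citric acid, 0 °C
Reagents that add atoms: none
Why: Proposed new method: DBU deprotonates 16 reversibly at C6 and at C8, and the C8-deprotonated tautomer is a dienolate (O4–C4=C4a–C8a=C8) whose α-carbon C4a adds to the neutral lactone carbonyl C5 on the same chain, after which the tetrahedral intermediate expels the side-chain alkoxide and trione 17 enolises irreversibly to the 5,7-dihydroxy arene. The closest known reaction type is the Claisen (Dieckmann-type) cyclisation of 3,5,7-trioxoalkanoates to acylphloroglucinols, the laboratory counterpart of the chalcone synthase step; new are the α-carbon of a cyclic vinylogous ester as the nucleophile and a γ-lactone as the acyl donor. Ring A closes in the 6-(enolexo)-exo-trig mode, the only strain-free closure open to the chain, since C8 could only form a four-membered ring and aldol attack of C6 on C4 would need a bridgehead alkene. No stereocentre is formed: the uncontrolled centres at C6 and C8 become sp2, the carbinol carbon keeps its R configuration because the acyl–oxygen and not the alkyl–oxygen bond of the lactone breaks, and C2 is carried through because an amidine base does not reach the C3 protons needed for retro-oxa-Michael opening. The step needs C-acylation at C4a to outrun proton return and opening of ring C, which the substrate should secure by Curtin–Hammett access to the reactive tautomer, by the 1,3-dicarbonyl activation of the lactone and by the irreversibility of aromatisation, while the regiochemistry of ring A (prenyl at C8, hydroxyalkyl at C6, O1 on C8a) is fixed beforehand by the order of the chain.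

Step 8
Reactants: 18 (2S)-2-{4-[(tert-butyldimethylsilyl)oxy]phenyl}-5,7-dihydroxy-6-[(2R)-2-hydroxy-3-methylbut-3-en-1-yl]-8-(3-methylbut-2-en-1-yl)-2,3-dihydro-4H-chromen-4-one
Product: 19 (2S)-5,7-dihydroxy-6-[(2R)-2-hydroxy-3-methylbut-3-en-1-yl]-2-(4-hydroxyphenyl)-8-(3-methylbut-2-en-1-yl)-2,3-dihydro-4H-chromen-4-one
Conditions: KHF2 (2.5 equiv), MeOH, rt
Reagents that add atoms: none
Why: Fluoride cleavage of an aryl silyl ether with KHF2 in methanol, which is selective for phenolic silyl ethers and close to neutral, so that neither C2 (base-labile through the chalcone) nor the allylic alcohol and the prenyl group (acid-labile) should be at risk.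

Compound list
1 | methyl acetoacetate | COC(=O)CC(C)=O | starting material
2 | prenyl bromide (1-bromo-3-methylbut-2-ene) | CC(C)=CCBr | starting material
3 | sodium lithium dianion of methyl acetoacetate | [Na+].[Li+].COC(=O)[CH-]C(=O)[CH2-] | intermediate
4 | methyl 7-methyl-3-oxooct-6-enoate | COC(=O)CC(=O)CCC=C(C)C | intermediate
5 | methacrolein | C=C(C)C=O | starting material
6 | rac-2-(prop-1-en-2-yl)oxirane | C=C(C)C1CO1 | intermediate
7 | (2S)-2-(prop-1-en-2-yl)oxirane | C=C(C)[C@H]1CO1 | intermediate
8 | methyl 2-[(2R)-2-hydroxy-3-methylbut-3-en-1-yl]-7-methyl-3-oxooct-6-enoate (sodium alkoxide in the flask) | C=C(C)[C@H](O)CC(C(=O)OC)C(=O)CCC=C(C)C | intermediate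
9 | (5R)-3-(5-methylhex-4-enoyl)-5-(prop-1-en-2-yl)oxolan-2-one (C3 epimers) | C=C(C)[C@H]1CC(C(=O)CCC=C(C)C)C(=O)O1 | intermediate
10 | methyl (E)-3-methoxybut-2-enoate | CO/C(C)=C/C(=O)OC | starting material
11 | 4-[(tert-butyldimethylsilyl)oxy]benzaldehyde | CC(C)(C)[Si](C)(C)Oc1ccc(C=O)cc1 | starting material
12 | Brassard's diene, 1,3-dimethoxy-1-(trimethylsilyloxy)buta-1,3-diene | C=C(OC)C=C(OC)O[Si](C)(C)C | intermediate
13 | (6S)-6-{4-[(tert-butyldimethylsilyl)oxy]phenyl}-4-methoxy-5,6-dihydro-2H-pyran-2-one | O=C1C=C(OC)C[C@@H](c2ccc(O[Si](C)(C)C(C)(C)C)cc2)O1 | intermediate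
14 | dilithium dianion of 9 (lactone C3 and chain CH2 next to the ketone) | [Li+].[Li+].C=C(C)[C@H]1C[C-](C(=O)[CH-]CC=C(C)C)C(=O)O1 | intermediate
15 | (5R)-3-[(4E,7S)-7-{4-[(tert-butyldimethylsilyl)oxy]phenyl}-7-hydroxy-5-methoxy-2-(3-methylbut-2-en-1-yl)-3-oxohept-4-enoyl]-5-(prop-1-en-2-yl)oxolan-2-one | CO/C(C[C@@H](c1ccc(O[Si](C)(C)C(C)(C)C)cc1)O)=C/C(=O)C(CC=C(C)C)C(=O)C1C[C@H](C(C)=C)OC1=O | intermediate
16 | (2S)-2-{4-[(tert-butyldimethylsilyl)oxy]phenyl}-6-{5-methyl-1-oxo-1-[(5R)-2-oxo-5-(prop-1-en-2-yl)oxolan-3-yl]hex-4-en-2-yl}-2,3-dihydro-4H-pyran-4-one | O=C1C[C@@H](c2ccc(O[Si](C)(C)C(C)(C)C)cc2)OC(=C1)C(CC=C(C)C)C(=O)C1C[C@H](C(C)=C)OC1=O | intermediate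
17 | (2S)-2-{4-[(tert-butyldimethylsilyl)oxy]phenyl}-6-[(2R)-2-hydroxy-3-methylbut-3-en-1-yl]-8-(3-methylbut-2-en-1-yl)-2,3-dihydro-4H-chromene-4,5,7(6H,8H)-trione | O=C1C[C@@H](c3ccc(O[Si](C)(C)C(C)(C)C)cc3)OC2=C1C(=O)C(C[C@@H](O)C(C)=C)C(=O)C2CC=C(C)C | intermediate
18 | (2S)-2-{4-[(tert-butyldimethylsilyl)oxy]phenyl}-5,7-dihydroxy-6-[(2R)-2-hydroxy-3-methylbut-3-en-1-yl]-8-(3-methylbut-2-en-1-yl)-2,3-dihydro-4H-chromen-4-one | C=C(C)[C@H](O)Cc1c(O)c(CC=C(C)C)c2c(c1O)C(=O)C[C@@H](c1ccc(O[Si](C)(C)C(C)(C)C)cc1)O2 | intermediate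
19 | (2S)-5,7-dihydroxy-6-[(2R)-2-hydroxy-3-methylbut-3-en-1-yl]-2-(4-hydroxyphenyl)-8-(3-methylbut-2-en-1-yl)-2,3-dihydro-4H-chromen-4-one | C=C(C)[C@H](O)Cc1c(O)c(CC=C(C)C)c2c(c1O)C(=O)C[C@@H](c1ccc(O)cc1)O2 | target

Total step count: 8. Longest linear sequence: 6 steps (2, 3, 4, 6, 7, 8).

Steps most likely to fail

1. Step 7 (proposed new method). The ring closure may stall because the chain rests as its unreactive C6 enolate and proton return outruns acylation at C4a. Ring C may also open by retro-oxa-Michael reaction on longer exposure to base, with loss of the C2 configuration. The fallback uses known reactions: C5 is brought in as carbon monoxide and ring A is closed by an ordinary ketone-enolate Dieckmann condensation. It sets out from 16. Saponification of the lactone with LiOH in aqueous THF and decarboxylation of the β-keto acid on mild acidification (the known decarboxylative opening of α-acyl lactones) would give the hydroxy ketone (2S)-2-{4-[(tert-butyldimethylsilyl)oxy]phenyl}-6-[(9R)-9-hydroxy-2,10-dimethyl-6-oxoundeca-2,10-dien-5-yl]-2,3-dihydro-4H-pyran-4-one F1. I2/pyridine in CH2Cl2 would iodinate the α-carbon of the vinylogous ester (C4a) to the 5-iodo compound F2. Methoxycarbonylation of the alkenyl iodide with Pd(OAc)2/1,1′-bis(diphenylphosphino)ferrocene, CO (1 atm), MeOH and Et3N would give the methyl 5-carboxylate F3. t-BuOK in THF at −40 °C would then close the C6 enolate onto this ester and, after enolisation, come back to the route at 18.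

2. Step 6. The dianion may act as a base toward the C5 protons of 13 (ring opening of the lactone by elimination) or add in the conjugate sense at the methoxy-bearing carbon. In the acid stage the open-chain adduct may close through a chain enol oxygen to a 4-pyranone instead of through the hemiketal. The fallback uses an open-chain, chelating acyl donor and sets out from 13. Me(MeO)NH·HCl/i-PrMgCl in THF would open the lactone to the Weinreb amide (2E,5S)-5-{4-[(tert-butyldimethylsilyl)oxy]phenyl}-5-hydroxy-N,3-dimethoxy-N-methylpent-2-enamide F4, and TESCl/imidazole would give its triethylsilyl ether F5. Dianion 14 would be acylated by F5 through a stable chelated tetrahedral intermediate (known acylation of β-keto ester dianions by Weinreb amides) to the silyl-protected diketo lactone F6. TsOH·H2O in wet CH2Cl2 would then remove the triethylsilyl group, close the hemiketal and hydrolyse the enol ether, coming back to the route at 16.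

3. Step 4. The β-keto ester enolate is a sluggish nucleophile toward epoxides, so opening at the allylic carbon or in the SN2′ sense, and retro-Claisen cleavage by methoxide at the temperature needed, may take over. The fallback builds the lactone first and adds the acyl group afterwards, and sets out from 7. Diethyl malonate/NaOEt in EtOH would give ethyl (5R)-2-oxo-5-(prop-1-en-2-yl)oxolane-3-carboxylate F7 (malonate opening of an alkenyl oxirane with lactonisation). NaOH, then warm dilute acid, would saponify and decarboxylate it to (5R)-5-(prop-1-en-2-yl)oxolan-2-one F8. The lithium enolate of F8 (LDA, 2.1 equiv, THF, −78 °C) would be acylated in a crossed Claisen condensation by ethyl 5-methylhex-4-enoate F9 (from the Johnson–Claisen rearrangement of 2-methylbut-3-en-2-ol with triethyl orthoacetate), coming back to the route at 9.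

Further compounds
F1 | step 7 | (2S)-2-{4-[(tert-butyldimethylsilyl)oxy]phenyl}-6-[(9R)-9-hydroxy-2,10-dimethyl-6-oxoundeca-2,10-dien-5-yl]-2,3-dihydro-4H-pyran-4-one | O=C1C[C@@H](c2ccc(O[Si](C)(C)C(C)(C)C)cc2)OC(=C1)C(CC=C(C)C)C(=O)CC[C@@H](O)C(C)=C
F2 | step 7 | (2S)-2-{4-[(tert-butyldimethylsilyl)oxy]phenyl}-6-[(9R)-9-hydroxy-2,10-dimethyl-6-oxoundeca-2,10-dien-5-yl]-5-iodo-2,3-dihydro-4H-pyran-4-one | O=C1C[C@@H](c2ccc(O[Si](C)(C)C(C)(C)C)cc2)OC(=C1I)C(CC=C(C)C)C(=O)CC[C@@H](O)C(C)=C
F3 | step 7 | methyl (2S)-2-{4-[(tert-butyldimethylsilyl)oxy]phenyl}-6-[(9R)-9-hydroxy-2,10-dimethyl-6-oxoundeca-2,10-dien-5-yl]-4-oxo-3,4-dihydro-2H-pyran-5-carboxylate | O=C1C[C@@H](c2ccc(O[Si](C)(C)C(C)(C)C)cc2)OC(=C1C(=O)OC)C(CC=C(C)C)C(=O)CC[C@@H](O)C(C)=C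
F4 | step 6 | (2E,5S)-5-{4-[(tert-butyldimethylsilyl)oxy]phenyl}-5-hydroxy-N,3-dimethoxy-N-methylpent-2-enamide | CO/C(C[C@@H](c1ccc(O[Si](C)(C)C(C)(C)C)cc1)O)=C/C(=O)N(C)OC
F5 | step 6 | (2E,5S)-5-{4-[(tert-butyldimethylsilyl)oxy]phenyl}-N,3-dimethoxy-N-methyl-5-[(triethylsilyl)oxy]pent-2-enamide | CO/C(C[C@@H](c1ccc(O[Si](C)(C)C(C)(C)C)cc1)O[Si](CC)(CC)CC)=C/C(=O)N(C)OC
F6 | step 6 | (5R)-3-[(4E,7S)-7-{4-[(tert-butyldimethylsilyl)oxy]phenyl}-5-methoxy-2-(3-methylbut-2-en-1-yl)-3-oxo-7-[(triethylsilyl)oxy]hept-4-enoyl]-5-(prop-1-en-2-yl)oxolan-2-one | CO/C(C[C@@H](c1ccc(O[Si](C)(C)C(C)(C)C)cc1)O[Si](CC)(CC)CC)=C/C(=O)C(CC=C(C)C)C(=O)C1C[C@H](C(C)=C)OC1=O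
F7 | step 4 | ethyl (5R)-2-oxo-5-(prop-1-en-2-yl)oxolane-3-carboxylate | CCOC(=O)C1C[C@H](C(C)=C)OC1=O
F8 | step 4 | (5R)-5-(prop-1-en-2-yl)oxolan-2-one | C=C(C)[C@H]1CCC(=O)O1
F9 | step 4 | ethyl 5-methylhex-4-enoate | CCOC(=O)CCC=C(C)C
A1 | direct plan | 6-bromo-5,7-bis(methoxymethoxy)-8-(3-methylbut-2-en-1-yl)-4H-chromen-4-one | O=c1ccoc2c(CC=C(C)C)c(OCOC)c(Br)c(OCOC)c12
A2 | direct plan | (2S)-6-bromo-5,7-bis(methoxymethoxy)-2-[4-(methoxymethoxy)phenyl]-8-(3-methylbut-2-en-1-yl)-2,3-dihydro-4H-chromen-4-one | Brc1c(OCOC)c(CC=C(C)C)c2c(c1OCOC)C(=O)C[C@@H](c1ccc(OCOC)cc1)O2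
A3 | direct plan | (2S)-6-[(2R)-2-hydroxy-3-methylbut-3-en-1-yl]-5,7-bis(methoxymethoxy)-2-[4-(methoxymethoxy)phenyl]-8-(3-methylbut-2-en-1-yl)-2,3-dihydro-4H-chromen-4-one | C=C(C)[C@H](O)Cc1c(OCOC)c(CC=C(C)C)c2c(c1OCOC)C(=O)C[C@@H](c1ccc(OCOC)cc1)O2
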